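Megaphone is cut at the bond between the aryl ring and the benzylic carbinol carbon C7. The last step unites a 3,4,5-trimethoxyphenyltitanium reagent with the complete keto aldehyde, which already carries ring stereocentres C4 and C6 and the methyl-bearing C8. The step exploits two features: C8 sits between the aldehyde and the quaternary ring carbon C6, so Felkin–Anh addition anti to C6 gives the 7,8-syn carbinol; and the ring carbonyl C1 is a neopentyl enone, inert to ArTi(OiPr)3, so no protecting group is needed. The aldehyde comes from (R)-4-methoxycyclohexenone by Ir-catalysed crotylation of a β-keto ester (C8), ozonolysis and Pd-catalysed decarboxylative allylation anti to the methoxy group (C6).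

Key step: step 8

Numbering used for atoms: cyclohexenone ring C1 (C=O), C2=C3, C4 (OMe), C5 (CH2), C6 (quaternary); side chain C8 (CHMe, on C6) and C7 (carbinol).

Remark: 1,4-dioxaspiro[4.5]dec-6-en-8-one (1) is treated as a commercial material.

Remark: the sense of induction of the catalysts in steps 1 and 5 is assigned by analogy; both enantiomers of each ligand are available, and the one that gives the stated configuration is used.

Step 1
Reactants: 1 1,4-dioxaspiro[4.5]dec-6-en-8-one
Product: 2 (8R)-1,4-dioxaspiro[4.5]dec-6-en-8-ol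
Conditions: RuCl(p-cymene)[(R,R)-TsDPEN] (1 mol%), HCO2Na, Bu4NCl (cat.), CH2Cl2/H2O, rt
Reagents that add atoms: none
Why: Noyori–Ikariya asymmetric transfer hydrogenation should reduce the enone carbonyl 1,2-selectively through the outer-sphere Ru–H/N–H transition state, the ring C=C taking the place of the aryl group of an aryl ketone so that the (R,R)-catalyst sets the (8R) carbinol (megaphone C4), while the buffered formate medium leaves the ketal intact.

Step 2
Reactants: 2 (8R)-1,4-dioxaspiro[4.5]dec-6-en-8-ol
Product: 4 (4R)-4-methoxycyclohex-2-en-1-one, via methyl ether ketal 3 (not isolated)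
Conditions: NaH, MeI, THF, 0 °C→rt; then 1 M aq. HCl, rt
Reagents that add atoms: iodomethane (CI); water (O)
Why: Williamson etherification of the sodium alkoxide followed by acid hydrolysis of the allylic ketal in the same flask should unveil the enone without touching the C4 stereocentre, which is not epimerisable under these conditions.

Step 3
Reactants: 5 2-(trimethylsilyl)ethanol
Product: 6 2-(trimethylsilyl)ethyl 1H-imidazole-1-carboxylate
Conditions: CDI, CH2Cl2, 0 °C→rt
Reagents that add atoms: 1,1'-carbonyldiimidazole (O=C(n1ccnc1)n1ccnc1)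
Why: Acyl substitution at CDI by the primary alcohol should give the imidazole carbamate, a stable alkoxycarbonyl donor for enolate C-acylation.

Step 4
Reactants: 4 (4R)-4-methoxycyclohex-2-en-1-one; 6 2-(trimethylsilyl)ethyl 1H-imidazole-1-carboxylate
Product: 8 2-(trimethylsilyl)ethyl (5R)-5-methoxy-2-oxocyclohex-3-ene-1-carboxylate (C1 epimers, used as such), via lithium dienolate 7 (not isolated)
Conditions: LiHMDS, THF, −78 °C; then 6, BF3·OEt2, −78 °C
Reagents that add atoms: none
Why: Kinetic α'-deprotonation gives the cross-conjugated dienolate, which should undergo Claisen-type C-acylation with the BF3-activated imidazole carboxylate at megaphone C6, the new ring stereocentre being epimeric and irrelevant because it is rebuilt in step 7.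

Step 5
Reactants: 8 2-(trimethylsilyl)ethyl (5R)-5-methoxy-2-oxocyclohex-3-ene-1-carboxylate
Product: 9 2-(trimethylsilyl)ethyl (5R)-1-[(2R)-but-3-en-2-yl]-5-methoxy-2-oxocyclohex-3-ene-1-carboxylate (C1 epimers, used as such)
Conditions: [Ir(cod)Cl]2 (2 mol%), Me-THQphos (4 mol%; enantiomer as stated in the remark), TBD (10 mol%), (E)-crotyl chloride, proton sponge, LiBr, THF, 25 °C
Reagents that add atoms: (E)-crotyl chloride (C/C=C/CCl)
Why: Iridium-catalysed branched-selective asymmetric allylic alkylation of the β-keto ester enolate should attack the methyl-bearing terminus of the π-crotyl iridium complex so that the catalyst sets the allylic carbon C8 as (R), whereas the configuration of the ester-bearing quaternary carbon is of no consequence because that centre is planarised in step 7.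

Step 6
Reactants: 9 2-(trimethylsilyl)ethyl (5R)-1-[(2R)-but-3-en-2-yl]-5-methoxy-2-oxocyclohex-3-ene-1-carboxylate
Product: 11 2-(trimethylsilyl)ethyl (5R)-5-methoxy-2-oxo-1-[(2S)-1-oxopropan-2-yl]cyclohex-3-ene-1-carboxylate, via secondary ozonide 10 (not isolated)
Conditions: O3, CH2Cl2, −78 °C (Sudan Red 7B end-point); then PPh3, −78 °C→rt
Reagents that add atoms: ozone ([O-][O+]=O)
Why: Ozonolysis (Criegee mechanism) under indicator control should cleave only the electron-rich monosubstituted vinyl group, the conjugated enone C=C reacting much more slowly, and the neutral reductive work-up leaves the C8 stereocentre next to the new aldehyde untouched.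

Step 7
Reactants: 11 2-(trimethylsilyl)ethyl (5R)-5-methoxy-2-oxo-1-[(2S)-1-oxopropan-2-yl]cyclohex-3-ene-1-carboxylate
Product: 13 (2S)-2-[(1R,5R)-5-methoxy-2-oxo-1-(prop-2-en-1-yl)cyclohex-3-en-1-yl]propanal, via tetrabutylammonium carboxylate 12 (not isolated)
Conditions: Pd2(dba)3 (5 mol%), (S)-t-BuPHOX (12.5 mol%), allyl methyl carbonate, TBAT, THF, 25 °C
Reagents that add atoms: allyl methyl carbonate (C=CCOC(=O)OC)
Why: In this fluoride-triggered decarboxylative Tsuji–Trost allylation, fluoride cleaves the 2-(trimethylsilyl)ethyl ester to carboxylate 12, which loses CO2 at the π-allylpalladium cation and is allylated at C6, the quaternary stereocentre being set by allyl delivery to the dienolate face anti to the C4 methoxy group, a bias that the (S)-PHOX ligand should reinforce by analogy with 2-alkyl-2-allylcyclohexanones.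

Step 8
Reactants: 13 (2S)-2-[(1R,5R)-5-methoxy-2-oxo-1-(prop-2-en-1-yl)cyclohex-3-en-1-yl]propanal; 14 5-bromo-1,2,3-trimethoxybenzene
Product: 17 megaphone, via arylmagnesium bromide 15 (not isolated), via aryltitanium triisopropoxide 16 (not isolated)
Conditions: 14, Mg, THF, rt→40 °C; ClTi(OiPr)3, −78→0 °C; then 13, THF, −78→−20 °C; aq. NH4Cl
Reagents that add atoms: none
Why: Bromide 14 is converted into Grignard reagent 15 and transmetallated to aryltitanium 16, which transfers its aryl group to the aldehyde carbon C7 of 13 through a four-centre Ti–O/C–C transition state. The closest known reaction type is the chemoselective addition of RTi(OiPr)3 reagents to aldehydes under Felkin–Anh 1,2-induction. No ring is closed. The new stereocentre C7 is controlled by C8: the quaternary ring carbon C6 stands anti to the incoming aryl, the C8 methyl sits inside and the C8 hydrogen outside, which should give the 7,8-syn (7R) alcohol. The step needs aldehyde-over-enone selectivity and no enolisation at C8; the ring carbonyl C1 is flanked by quaternary C6, organotitanium triisopropoxides neither add to ketones nor conjugate-add at low temperature, and they are non-basic.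

Compound list
1 | 1,4-dioxaspiro[4.5]dec-6-en-8-one | O=C1CCC2(OCCO2)C=C1 | starting material
2 | (8R)-1,4-dioxaspiro[4.5]dec-6-en-8-ol | O[C@@H]1CCC2(OCCO2)C=C1 | intermediate
3 | (8R)-8-methoxy-1,4-dioxaspiro[4.5]dec-6-ene | CO[C@@H]1CCC2(OCCO2)C=C1 | intermediate
4 | (4R)-4-methoxycyclohex-2-en-1-one | CO[C@@H]1CCC(=O)C=C1 | intermediate
5 | 2-(trimethylsilyl)ethanol | C[Si](C)(C)CCO | starting material
6 | 2-(trimethylsilyl)ethyl 1H-imidazole-1-carboxylate | C[Si](C)(C)CCOC(=O)n1ccnc1 | intermediate
7 | lithium (4R)-4-methoxycyclohexa-1,5-dien-1-olate | [Li+].CO[C@@H]1CC=C([O-])C=C1 | intermediate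
8 | 2-(trimethylsilyl)ethyl (5R)-5-methoxy-2-oxocyclohex-3-ene-1-carboxylate | CO[C@@H]1CC(C(=O)OCC[Si](C)(C)C)C(=O)C=C1 | intermediate
9 | 2-(trimethylsilyl)ethyl (5R)-1-[(2R)-but-3-en-2-yl]-5-methoxy-2-oxocyclohex-3-ene-1-carboxylate | CO[C@@H]1CC([C@H](C)C=C)(C(=O)OCC[Si](C)(C)C)C(=O)C=C1 | intermediate
10 | 2-(trimethylsilyl)ethyl (5R)-5-methoxy-2-oxo-1-[(1S)-1-(1,2,4-trioxolan-3-yl)ethyl]cyclohex-3-ene-1-carboxylate | CO[C@@H]1CC([C@H](C)C2OCOO2)(C(=O)OCC[Si](C)(C)C)C(=O)C=C1 | intermediate
11 | 2-(trimethylsilyl)ethyl (5R)-5-methoxy-2-oxo-1-[(2S)-1-oxopropan-2-yl]cyclohex-3-ene-1-carboxylate | CO[C@@H]1CC([C@H](C)C=O)(C(=O)OCC[Si](C)(C)C)C(=O)C=C1 | intermediate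
12 | tetrabutylammonium (5R)-5-methoxy-2-oxo-1-[(2S)-1-oxopropan-2-yl]cyclohex-3-ene-1-carboxylate | CCCC[N+](CCCC)(CCCC)CCCC.CO[C@@H]1CC([C@H](C)C=O)(C(=O)[O-])C(=O)C=C1 | intermediate
13 | (2S)-2-[(1R,5R)-5-methoxy-2-oxo-1-(prop-2-en-1-yl)cyclohex-3-en-1-yl]propanal | C=CC[C@]1([C@H](C)C=O)C[C@@H](OC)C=CC1=O | intermediate
14 | 5-bromo-1,2,3-trimethoxybenzene | COc1cc(Br)cc(OC)c1OC | starting material
15 | (3,4,5-trimethoxyphenyl)magnesium bromide | COc1cc([Mg]Br)cc(OC)c1OC | intermediate
16 | tri(propan-2-yloxy)(3,4,5-trimethoxyphenyl)titanium | COc1cc([Ti](OC(C)C)(OC(C)C)OC(C)C)cc(OC)c1OC | intermediate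
17 | megaphone, (4R,6R)-6-[(1R,2S)-1-hydroxy-1-(3,4,5-trimethoxyphenyl)propan-2-yl]-4-methoxy-6-(prop-2-en-1-yl)cyclohex-2-en-1-one | C=CC[C@]1([C@H](C)[C@@H](O)c2cc(OC)c(OC)c(OC)c2)C[C@@H](OC)C=CC1=O | target

Total step count: 8. Longest linear sequence: 7 (steps 1, 2, 4, 5, 6, 7, 8).

Steps most likely to fail

1. Step 8 (key step). What may go wrong: insufficient facial discrimination at the aldehyde (Felkin versus anti-Felkin attack), or attack on the enone if the hindered aldehyde reacts slowly. Fallback: replace substrate control by a stoichiometric titanium reagent with catalyst-controlled aryl transfer from zinc. Setting out from 13, (3,4,5-trimethoxyphenyl)boronic acid is transmetallated with diethylzinc (toluene, 60 °C) to ethyl(3,4,5-trimethoxyphenyl)zinc F1. F1 is added to 13 at 0 °C in the presence of a chiral β-amino alcohol ligand (a 3-exo-morpholinoisoborneol, enantiomer matched to the Felkin preference), which comes back to the route at 17. Mixed arylzinc reagents of this kind leave ketones and enones untouched.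

2. Step 7. What may go wrong: epimerisation at C8 through enolisation of the free aldehyde by fluoride or methoxide, or capture of the aldehyde by the enolate oxygen (cyclic hemiacetal formation and O-allylation). Fallback: mask the aldehyde. Setting out from 11, trimethyl orthoformate and PPTS in methanol should give the dimethyl acetal 2-(trimethylsilyl)ethyl (5R)-1-[(2S)-1,1-dimethoxypropan-2-yl]-5-methoxy-2-oxocyclohex-3-ene-1-carboxylate F2. The same fluoride-triggered palladium allylation then gives the allylated acetal (4R,6R)-6-[(2S)-1,1-dimethoxypropan-2-yl]-4-methoxy-6-(prop-2-en-1-yl)cyclohex-2-en-1-one F3. Mild hydrolysis (aqueous oxalic acid, THF) comes back to the route at 13.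

3. Step 5. What may go wrong: loss of branched regioselectivity or of enantiofacial control with the small methyl-substituted allyl unit, or base-induced side reactions of the enone. Fallback: build C8 by conjugate addition instead of allylic substitution. Setting out from 8, a bifunctional thiourea-catalysed Michael addition to (E)-1-nitropropene should give the nitro compound 2-(trimethylsilyl)ethyl (5R)-5-methoxy-1-[(2S)-1-nitropropan-2-yl]-2-oxocyclohex-3-ene-1-carboxylate F4, with catalyst control at C8. A TiCl3-mediated Nef reaction (aq. TiCl3, NH4OAc, THF) converts the nitromethyl group into the aldehyde and comes back to the route at 11.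

Further compounds
F1 | step 8 | ethyl(3,4,5-trimethoxyphenyl)zinc | CC[Zn]c1cc(OC)c(OC)c(OC)c1
F2 | step 7 | 2-(trimethylsilyl)ethyl (5R)-1-[(2S)-1,1-dimethoxypropan-2-yl]-5-methoxy-2-oxocyclohex-3-ene-1-carboxylate | CO[C@@H]1CC([C@H](C)C(OC)OC)(C(=O)OCC[Si](C)(C)C)C(=O)C=C1
F3 | step 7 | (4R,6R)-6-[(2S)-1,1-dimethoxypropan-2-yl]-4-methoxy-6-(prop-2-en-1-yl)cyclohex-2-en-1-one | C=CC[C@]1([C@H](C)C(OC)OC)C[C@@H](OC)C=CC1=O
F4 | step 5 | 2-(trimethylsilyl)ethyl (5R)-5-methoxy-1-[(2S)-1-nitropropan-2-yl]-2-oxocyclohex-3-ene-1-carboxylate | CO[C@@H]1CC([C@H](C)C[N+](=O)[O-])(C(=O)OCC[Si](C)(C)C)C(=O)C=C1
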